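**Strategy.** Everything rests on reading the C1–C4 edge of the tetralin as a masked lactone: C2 and C3 with their hydroxymethyl groups correspond to Cβ, Cα, the acetal carbon and the carbonyl carbon of a 5-alkoxybutenolide, while ring C delivers C1 as a dithiane carbanion and ring E delivers C4 as a benzylic bromide. In a single flask the carbanion adds to Cβ and the enolate so formed, which already carries the future tertiary oxygen, is benzylated; this gives bonds C1–C2 and C3–C4 and the stereocentres C2 and C3. The substrate is O-benzylated 5,5'-bivanillin with ring C as 1,3-dithiane and ring B as dioxolane. The tetrahydrofuran arm follows by established steps.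

Key step: step 12

Remark: ring A is an isovanillyl unit (3-OH, 4-OMe) and ring E a vanillyl unit (4-OH, 3-OMe), so two different benzylic bromides are used. The (5R) acetal with anti addition and anti alkylation maps onto 2S,3S of the tetralin and, used a second time, onto 3R,4S of the tetrahydrofuran. Bn = benzyl, Men = (1R,2S,5R)-menthyl; ring B and ring C are the biaryl rings that carry the tetrahydrofuran arm and the tetralin arm.

Step 1
Reactants: 1 vanillin (two molecules)
Product: 2 5,5'-bivanillin
Conditions: Na2S2O8, FeSO4·7H2O (cat.), H2O, 50 °C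
Reagents that add atoms: vanillin (the second molecule of 1), COc1cc(C=O)ccc1O
Why: Oxidative phenol coupling with Na2S2O8 and catalytic FeSO4 joins two vanillin phenoxyl radicals at the only free position ortho to OH, a long-established dimerisation.

Step 2
Reactants: 2 5,5'-bivanillin
Product: 3 bivanillin dibenzyl ether
Conditions: BnBr, K2CO3, DMF, 60 °C
Reagents that add atoms: benzyl bromide, BrCc1ccccc1
Why: Williamson etherification caps both phenols with a group that tolerates organolithium, hydride and acid steps and leaves by hydrogenolysis at the end.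

Step 3
Reactants: 3 bivanillin dibenzyl ether
Product: 4 mono-dithiane mono-aldehyde
Conditions: HS(CH2)3SH (1.0 equiv), BF3·OEt2 (cat.), CH2Cl2, 0 °C; chromatography, recovered 3 recycled
Reagents that add atoms: propane-1,3-dithiol, SCCCS
Why: Lewis acid-catalysed thioacetalisation with one equivalent of dithiol should give the mono-dithiane as the main component of a statistical mixture separable by polarity, and it is done before the O,O-acetal because these conditions would also convert a dioxolane.

Step 4
Reactants: 4 mono-dithiane mono-aldehyde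
Product: 5 ring C dithiane with ring B dioxolane
Conditions: HOCH2CH2OH, p-TsOH·H2O (cat.), toluene, reflux, Dean–Stark
Reagents that add atoms: ethylene glycol, OCCO
Why: Acid-catalysed acetalisation with azeotropic removal of water masks the remaining aldehyde while the dithiane is inert.

Step 5
Reactants: 6 furfural
Product: 7 5-hydroxyfuran-2(5H)-one
Conditions: O2, visible light, methylene blue (cat.), MeOH, rt
Reagents that add atoms: oxygen, O=O
Why: Singlet-oxygen [4+2] cycloaddition to the furan and methanol-induced fragmentation of the endoperoxide expel the formyl carbon as methyl formate, a standard photo-oxygenation.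

Step 6
Reactants: 7 5-hydroxyfuran-2(5H)-one; 8 (−)-menthol
Product: 9 (5R)-5-(l-menthyloxy)furan-2(5H)-one
Conditions: CSA (cat.), toluene, reflux, Dean–Stark; crystallisation from petroleum ether
Reagents that add atoms: none
Why: Acid-catalysed acetalisation of the pseudo-acid gives both C5 epimers, of which the (5R) epimer crystallises while the mother liquor is re-equilibrated under the same conditions, so the acetal carbon becomes the single stereocentre that controls all later additions.

Step 7
Reactants: 9 (5R)-5-(l-menthyloxy)furan-2(5H)-one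
Product: 10 3,4-cis-diol lactone
Conditions: OsO4 (cat.), N-methylmorpholine N-oxide, citric acid, t-BuOH/H2O, rt
Reagents that add atoms: N-methylmorpholine N-oxide, C[N+]1([O-])CCOCC1; water, O
Why: Catalytic OsO4 cis-dihydroxylation of the electron-poor alkene should occur anti to the menthyloxy group, and since both new carbinol centres disappear in step 9 the facial selectivity is not critical.

Step 8
Reactants: 10 3,4-cis-diol lactone
Product: 11 3,4-bis(benzyloxy) lactone
Conditions: BnOC(=NH)CCl3, TfOH (cat.), CH2Cl2/cyclohexane, 0 °C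
Reagents that add atoms: benzyl 2,2,2-trichloroacetimidate, ClC(Cl)(Cl)C(=N)OCc1ccccc1
Why: Acid-catalysed imidate benzylation etherifies both hydroxyls without base, which avoids premature elimination and leaves the acetal stereocentre untouched.

Step 9
Reactants: 11 3,4-bis(benzyloxy) lactone
Product: 12 (5R)-3-benzyloxy-5-(l-menthyloxy)furan-2(5H)-one
Conditions: DBU, CH2Cl2, 0 °C
Reagents that add atoms: none
Why: E1cB β-elimination of benzyl alcohol from the lactone enolate, well known for O-benzylated aldonolactones, gives the 3-alkoxybutenolide without touching C5, and it replaces a less certain C–O coupling on a 3-halobutenolide.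

Step 10
Reactants: 13 4-benzyloxy-3-methoxybenzyl alcohol
Product: 14 4-benzyloxy-3-methoxybenzyl bromide
Conditions: PBr3, Et2O, 0 °C; used at once
Reagents that add atoms: phosphorus tribromide, BrP(Br)Br
Why: Bromination of an electron-rich benzylic alcohol through its phosphite ester is routine and the labile bromide is used without storage.

Step 11
Reactants: 15 3-benzyloxy-4-methoxybenzyl alcohol
Product: 16 3-benzyloxy-4-methoxybenzyl bromide
Conditions: PBr3, Et2O, 0 °C; used at once
Reagents that add atoms: phosphorus tribromide, BrP(Br)Br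
Why: The same benzylic bromination provides the ring A electrophile.

Step 12
Reactants: 5 ring C dithiane with ring B dioxolane; 12 (5R)-3-benzyloxy-5-(l-menthyloxy)furan-2(5H)-one; 14 4-benzyloxy-3-methoxybenzyl bromide
Product: 19 tandem adduct lactone, via lithiated dithiane 17 (not isolated), via lithium enolate 18 (not isolated)
Conditions: n-BuLi, THF, −78 → −25 °C; DMPU, then 12, −78 °C; then 14, −78 → −30 °C
Reagents that add atoms: none
Why: Proposed new method: the delocalised carbanion 17 should add in 1,4-fashion to C4 of butenolide 12, and the lithium enolate 18, which already carries the benzyloxy group on C3, is then C-alkylated by bromide 14, so that the C1–C2 and C3–C4 bonds of the tetralin arm form in one flask. The closest known reaction is the tandem conjugate addition–enolate alkylation of 5-menthyloxyfuran-2(5H)-one with lithiated 2-aryl-1,3-dithianes; new here is the 3-alkoxy group, which turns the acceptor into an enol-ether-type alkene and makes the enolate fully substituted. No ring is closed. The stereocentre at lactone C4 (tetralin C2) follows from attack anti to the menthyloxy group on C5, and the quaternary centre at lactone C3 (tetralin C3) from alkylation anti to the new dithianyl-aryl group, which places benzyl trans and oxygen cis to it. The step needs 1,4- over 1,2-addition and over deprotonation at C5, which the soft aryl-stabilised anion, low temperature and DMPU should secure, and C- over O-alkylation, which the lithium enolate and the reactive benzylic bromide favour.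

Step 13
Reactants: 19 tandem adduct lactone
Product: 20 aryl ketone lactone
Conditions: Hg(ClO4)2·3H2O, CaCO3, THF/H2O, 0 °C → rt
Reagents that add atoms: water, O
Why: Thiophilic divalent mercury hydrolyses the dithiane to the aryl ketone while the carbonate buffer keeps the dioxolane and the acyloxy acetal intact, and the C–H next to the new ketone already sits in its more stable trans arrangement.

Step 14
Reactants: 20 aryl ketone lactone
Product: 21 ring C triol
Conditions: LiAlH4, THF, 0 °C → rt; NaOH/H2O work-up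
Reagents that add atoms: none
Why: Hydride reduction turns the ketone into the carbinol (an epimer mixture that converges in step 15) and the lactone acetal into the 1,4-diol with release of menthol, as known for 5-menthyloxy lactones, without touching C2 and C3.

Step 15
Reactants: 21 ring C triol
Product: 23 tetralin diol aldehyde, via tetralin dioxolane 22 (not isolated)
Conditions: TFA, CH2Cl2, 0 °C → rt; then H2O/THF, rt; aq. NaHCO3/MeOH work-up
Reagents that add atoms: water, O
Why: Ionisation of the carbinol para to the ring C ether gives a benzylic cation that ring E attacks para to its methoxy group in a 6-membered Friedel–Crafts closure (any cyclic ether formed first re-ionises), the aryl group settling pseudo-equatorial and trans to the C2 CH2OH so that C1 becomes S, and the aqueous acid then hydrolyses the dioxolane.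

Step 16
Reactants: 23 tetralin diol aldehyde
Product: 24 ring B dithiane diol
Conditions: HS(CH2)3SH, BF3·OEt2, CH2Cl2, 0 °C
Reagents that add atoms: propane-1,3-dithiol, SCCCS
Why: Chemoselective thioacetalisation of the aldehyde installs the second acyl-anion precursor, and free alcohols and benzyl ethers tolerate the brief Lewis acid exposure.

Step 17
Reactants: 24 ring B dithiane diol
Product: 25 ring B dithiane bis(benzyl ether)
Conditions: NaH, BnBr, Bu4NI (cat.), THF/DMF, 0 °C → rt
Reagents that add atoms: benzyl bromide, BrCc1ccccc1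
Why: Williamson benzylation of the two primary alcohols removes acidic protons before the organolithium step, and NaH does not deprotonate the dithiane.

Step 18
Reactants: 25 ring B dithiane bis(benzyl ether); 9 (5R)-5-(l-menthyloxy)furan-2(5H)-one
Product: 28 α-hydroxy lactone, via lithiated dithiane 26 (not isolated), via lithium enolate 27 (not isolated)
Conditions: n-BuLi, THF, −78 → −25 °C; 9, −78 °C; then (camphorsulfonyl)oxaziridine, −78 → −40 °C; aq. NH4Cl
Reagents that add atoms: (camphorsulfonyl)oxaziridine (either enantiomer), CC1(C)C2CCC13CS(=O)(=O)N4OC34C2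
Why: The established conjugate addition of a lithiated aryl dithiane to the unsubstituted 5-menthyloxybutenolide anti to the acetal substituent sets the future tetrahydrofuran C3, and the enolate is oxidised in the same flask by the N-sulfonyloxaziridine (tandem conjugate addition–enolate oxidation) to a carbinol whose configuration does not matter because it is planarised again in step 20.

Step 19
Reactants: 28 α-hydroxy lactone
Product: 29 α-benzyloxy lactone
Conditions: BnOC(=NH)CCl3, TfOH (cat.), CH2Cl2/cyclohexane, 0 °C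
Reagents that add atoms: benzyl 2,2,2-trichloroacetimidate, ClC(Cl)(Cl)C(=N)OCc1ccccc1
Why: Base-free imidate benzylation of the hindered α-hydroxy lactone avoids enolisation and C-benzylation.

Step 20
Reactants: 29 α-benzyloxy lactone; 16 3-benzyloxy-4-methoxybenzyl bromide
Product: 31 ring B quaternary lactone, via lithium enolate 30 (not isolated)
Conditions: LiN(i-Pr)2, THF, −78 °C; then 16, DMPU, −78 → −30 °C
Reagents that add atoms: none
Why: Alkylation of an α-alkoxy lactone enolate with a benzylic bromide occurs on the face opposite to the bulky C4 substituent, which gives the quaternary centre with benzyl trans and oxygen cis to that substituent as needed for tetrahydrofuran C4.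

Step 21
Reactants: 31 ring B quaternary lactone
Product: 32 ring B aryl ketone lactone
Conditions: Hg(ClO4)2·3H2O, CaCO3, THF/H2O, 0 °C → rt
Reagents that add atoms: water, O
Why: Buffered dithiane hydrolysis with divalent mercury repeats step 13 on a substrate that now carries only ethers besides the lactone acetal.

Step 22
Reactants: 32 ring B aryl ketone lactone
Product: 33 ring B triol
Conditions: LiAlH4, THF, 0 °C → rt; NaOH/H2O work-up
Reagents that add atoms: none
Why: As in step 14, hydride reduces ketone and lactone acetal to the benzylic carbinol and the two primary alcohols with loss of menthol, leaving the two stereocentres untouched.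

Step 23
Reactants: 33 ring B triol
Product: 34 octabenzyl ether of the target
Conditions: CSA (cat.), CH2Cl2, 0 °C
Reagents that add atoms: none
Why: Mild acid ionises the ring B benzylic carbinol and the CH2OH on the quaternary carbon captures the cation in the only possible 5-membered etherification under kinetic control, the aryl group ending trans to the C3 CH2OH (C2 S), while Friedel–Crafts attack by ring A is slower and needs stronger acid.

Step 24
Reactants: 34 octabenzyl ether of the target
Product: 35 CNP0252244.1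
Conditions: H2 (1 atm), Pd(OH)2/C, EtOAc/MeOH, rt
Reagents that add atoms: none
Why: Catalytic hydrogenolysis removes all eight O-benzyl groups, whereas the hindered, biaryl-bound benzylic C–O bond of the tetrahydrofuran should be cleaved far more slowly, so the reaction is stopped once the tertiary ethers are gone.

**Compound list**

1 | vanillin (4-hydroxy-3-methoxybenzaldehyde) | COc1cc(C=O)ccc1O | starting material
2 | 5,5'-bivanillin (6,6'-dihydroxy-5,5'-dimethoxybiphenyl-3,3'-dicarbaldehyde) | COc1cc(C=O)cc(-c2cc(C=O)cc(OC)c2O)c1O | intermediate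
3 | 6,6'-bis(benzyloxy)-5,5'-dimethoxybiphenyl-3,3'-dicarbaldehyde | COc1cc(C=O)cc(-c2cc(C=O)cc(OC)c2OCc2ccccc2)c1OCc1ccccc1 | intermediate
4 | 6,6'-bis(benzyloxy)-3'-(1,3-dithian-2-yl)-5,5'-dimethoxybiphenyl-3-carbaldehyde | COc1cc(C=O)cc(-c2cc(C3SCCCS3)cc(OC)c2OCc2ccccc2)c1OCc1ccccc1 | intermediate
5 | 2-[6,6'-bis(benzyloxy)-3'-(1,3-dioxolan-2-yl)-5,5'-dimethoxybiphenyl-3-yl]-1,3-dithiane (ring C dithiane, ring B dioxolane) | COc1cc(C2OCCO2)cc(-c2cc(C3SCCCS3)cc(OC)c2OCc2ccccc2)c1OCc1ccccc1 | intermediate
6 | furfural | O=Cc1ccco1 | starting material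
7 | 5-hydroxyfuran-2(5H)-one (racemic) | O=C1OC(O)C=C1 | intermediate
8 | (−)-menthol, (1R,2S,5R) | CC(C)[C@@H]1CC[C@@H](C)C[C@H]1O | starting material
9 | (5R)-5-(l-menthyloxy)furan-2(5H)-one | O=C1O[C@@H](O[C@@H]2C[C@H](C)CC[C@H]2C(C)C)C=C1 | intermediate
10 | (5R)-3,4-dihydroxy-5-(l-menthyloxy)dihydrofuran-2(3H)-one, cis-diol anti to menthyloxy | O=C1O[C@@H](O[C@@H]2C[C@H](C)CC[C@H]2C(C)C)[C@H](O)[C@@H]1O | intermediate
11 | 3,4-di-O-benzyl ether of 10 | O=C1O[C@@H](O[C@@H]2C[C@H](C)CC[C@H]2C(C)C)[C@H](OCc2ccccc2)[C@@H]1OCc1ccccc1 | intermediate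
12 | (5R)-3-benzyloxy-5-(l-menthyloxy)furan-2(5H)-one | O=C1O[C@@H](O[C@@H]2C[C@H](C)CC[C@H]2C(C)C)C=C1OCc1ccccc1 | intermediate
13 | 4-benzyloxy-3-methoxybenzyl alcohol | COc1cc(CO)ccc1OCc1ccccc1 | starting material
14 | 4-benzyloxy-3-methoxybenzyl bromide | COc1cc(CBr)ccc1OCc1ccccc1 | intermediate
15 | 3-benzyloxy-4-methoxybenzyl alcohol | COc1ccc(CO)cc1OCc1ccccc1 | starting material
16 | 3-benzyloxy-4-methoxybenzyl bromide | COc1ccc(CBr)cc1OCc1ccccc1 | intermediate
17 | 2-lithio-1,3-dithiane derived from 5 | COc1cc(C2OCCO2)cc(-c2cc(C3([Li])SCCCS3)cc(OC)c2OCc2ccccc2)c1OCc1ccccc1 | intermediate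
18 | lithium enolate of the 3-benzyloxy lactone, ring C dithianyl group at C4 trans to menthyloxy | [Li]OC1=C(OCc2ccccc2)[C@@H](C2(SCCCS2)c2cc(OC)c(OCc3ccccc3)c(-c3cc(C4OCCO4)cc(OC)c3OCc3ccccc3)c2)[C@H](O[C@@H]2C[C@H](C)CC[C@H]2C(C)C)O1 | intermediate
19 | (5R)-5-(l-menthyloxy)dihydrofuran-2(3H)-one with the 2-(ring C aryl)-1,3-dithian-2-yl group at C4 trans to menthyloxy, and benzyloxy plus 4-benzyloxy-3-methoxybenzyl at C3 (benzyl trans to dithianyl); ring B as dioxolane | O=C1O[C@@H](O[C@@H]2C[C@H](C)CC[C@H]2C(C)C)[C@H](C2(SCCCS2)c2cc(OC)c(OCc3ccccc3)c(-c3cc(C4OCCO4)cc(OC)c3OCc3ccccc3)c2)[C@@]1(OCc2ccccc2)Cc2ccc(OCc3ccccc3)c(OC)c2 | intermediate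
20 | 4-aroyl lactone from 19 (dithiane replaced by C=O, configuration unchanged) | O=C1O[C@@H](O[C@@H]2C[C@H](C)CC[C@H]2C(C)C)[C@H](C(=O)c2cc(OC)c(OCc3ccccc3)c(-c3cc(C4OCCO4)cc(OC)c3OCc3ccccc3)c2)[C@@]1(OCc2ccccc2)Cc2ccc(OCc3ccccc3)c(OC)c2 | intermediate
21 | open-chain triol: ring C aryl carbinol (both epimers), C2 CH2OH, C3 benzyloxy/CH2OH/4-benzyloxy-3-methoxybenzyl, C2 and C3 as in 19 | OC[C@H](C(O)c1cc(OC)c(OCc2ccccc2)c(-c2cc(C3OCCO3)cc(OC)c2OCc2ccccc2)c1)[C@@](CO)(OCc1ccccc1)Cc1ccc(OCc2ccccc2)c(OC)c1 | intermediate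
22 | (1S,2S,3S)-tetralin: 1-(ring C aryl), 2,3-bis(hydroxymethyl), 3-benzyloxy, 7-benzyloxy-6-methoxy; ring B still as dioxolane | COc1cc(C2OCCO2)cc(-c2cc([C@H]3c4cc(OCc5ccccc5)c(OC)cc4C[C@@](OCc4ccccc4)(CO)[C@@H]3CO)cc(OC)c2OCc2ccccc2)c1OCc1ccccc1 | intermediate
23 | the same (1S,2S,3S)-tetralin diol with ring B as free aldehyde | COc1cc(C=O)cc(-c2cc([C@H]3c4cc(OCc5ccccc5)c(OC)cc4C[C@@](OCc4ccccc4)(CO)[C@@H]3CO)cc(OC)c2OCc2ccccc2)c1OCc1ccccc1 | intermediate
24 | the same tetralin diol with ring B as 1,3-dithian-2-yl | COc1cc(C2SCCCS2)cc(-c2cc([C@H]3c4cc(OCc5ccccc5)c(OC)cc4C[C@@](OCc4ccccc4)(CO)[C@@H]3CO)cc(OC)c2OCc2ccccc2)c1OCc1ccccc1 | intermediate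
25 | bis(benzyl ether) of 24 at the two CH2OH groups | COc1cc(C2SCCCS2)cc(-c2cc([C@H]3c4cc(OCc5ccccc5)c(OC)cc4C[C@@](OCc4ccccc4)(COCc4ccccc4)[C@@H]3COCc3ccccc3)cc(OC)c2OCc2ccccc2)c1OCc1ccccc1 | intermediate
26 | 2-lithio-1,3-dithiane derived from 25 | COc1cc(C2([Li])SCCCS2)cc(-c2cc([C@H]3c4cc(OCc5ccccc5)c(OC)cc4C[C@@](OCc4ccccc4)(COCc4ccccc4)[C@@H]3COCc3ccccc3)cc(OC)c2OCc2ccccc2)c1OCc1ccccc1 | intermediate
27 | lithium enolate from 26 and 9, ring B dithianyl group at C4 trans to menthyloxy | [Li]OC1=C[C@@H](C2(SCCCS2)c2cc(OC)c(OCc3ccccc3)c(-c3cc([C@H]4c5cc(OCc6ccccc6)c(OC)cc5C[C@@](OCc5ccccc5)(COCc5ccccc5)[C@@H]4COCc4ccccc4)cc(OC)c3OCc3ccccc3)c2)[C@H](O[C@@H]2C[C@H](C)CC[C@H]2C(C)C)O1 | intermediate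
28 | (5R)-3-hydroxy-5-(l-menthyloxy)dihydrofuran-2(3H)-one with the 2-(ring B aryl)-1,3-dithian-2-yl group at C4 trans to menthyloxy and OH trans to dithianyl | O=C1O[C@@H](O[C@@H]2C[C@H](C)CC[C@H]2C(C)C)[C@H](C2(SCCCS2)c2cc(OC)c(OCc3ccccc3)c(-c3cc([C@H]4c5cc(OCc6ccccc6)c(OC)cc5C[C@@](OCc5ccccc5)(COCc5ccccc5)[C@@H]4COCc4ccccc4)cc(OC)c3OCc3ccccc3)c2)[C@H]1O | intermediate
29 | O-benzyl ether of 28 | O=C1O[C@@H](O[C@@H]2C[C@H](C)CC[C@H]2C(C)C)[C@H](C2(SCCCS2)c2cc(OC)c(OCc3ccccc3)c(-c3cc([C@H]4c5cc(OCc6ccccc6)c(OC)cc5C[C@@](OCc5ccccc5)(COCc5ccccc5)[C@@H]4COCc4ccccc4)cc(OC)c3OCc3ccccc3)c2)[C@H]1OCc1ccccc1 | intermediate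
30 | lithium enolate of 29 | [Li]OC1=C(OCc2ccccc2)[C@@H](C2(SCCCS2)c2cc(OC)c(OCc3ccccc3)c(-c3cc([C@H]4c5cc(OCc6ccccc6)c(OC)cc5C[C@@](OCc5ccccc5)(COCc5ccccc5)[C@@H]4COCc4ccccc4)cc(OC)c3OCc3ccccc3)c2)[C@H](O[C@@H]2C[C@H](C)CC[C@H]2C(C)C)O1 | intermediate
31 | ring B analogue of 19: C3 benzyloxy plus 3-benzyloxy-4-methoxybenzyl (trans to dithianyl), C4 dithianyl trans to menthyloxy | O=C1O[C@@H](O[C@@H]2C[C@H](C)CC[C@H]2C(C)C)[C@H](C2(SCCCS2)c2cc(OC)c(OCc3ccccc3)c(-c3cc([C@H]4c5cc(OCc6ccccc6)c(OC)cc5C[C@@](OCc5ccccc5)(COCc5ccccc5)[C@@H]4COCc4ccccc4)cc(OC)c3OCc3ccccc3)c2)[C@@]1(OCc2ccccc2)Cc2ccc(OC)c(OCc3ccccc3)c2 | intermediate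
32 | 4-aroyl lactone from 31 | O=C1O[C@@H](O[C@@H]2C[C@H](C)CC[C@H]2C(C)C)[C@H](C(=O)c2cc(OC)c(OCc3ccccc3)c(-c3cc([C@H]4c5cc(OCc6ccccc6)c(OC)cc5C[C@@](OCc5ccccc5)(COCc5ccccc5)[C@@H]4COCc4ccccc4)cc(OC)c3OCc3ccccc3)c2)[C@@]1(OCc2ccccc2)Cc2ccc(OC)c(OCc3ccccc3)c2 | intermediate
33 | open-chain triol of the tetrahydrofuran arm: ring B aryl carbinol (both epimers), CH2OH on the tertiary carbon, benzyloxy/CH2OH/3-benzyloxy-4-methoxybenzyl on the quaternary carbon | OC[C@H](C(O)c1cc(OC)c(OCc2ccccc2)c(-c2cc([C@H]3c4cc(OCc5ccccc5)c(OC)cc4C[C@@](OCc4ccccc4)(COCc4ccccc4)[C@@H]3COCc3ccccc3)cc(OC)c2OCc2ccccc2)c1)[C@@](CO)(OCc1ccccc1)Cc1ccc(OC)c(OCc2ccccc2)c1 | intermediate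
34 | target with all four phenols, both tertiary hydroxyls and the two tetralin CH2OH groups as benzyl ethers; tetrahydrofuran (2S,3R,4S), tetralin (1S,2S,3S) | COc1ccc(C[C@@]2(OCc3ccccc3)CO[C@H](c3cc(OC)c(OCc4ccccc4)c(-c4cc([C@H]5c6cc(OCc7ccccc7)c(OC)cc6C[C@@](OCc6ccccc6)(COCc6ccccc6)[C@@H]5COCc5ccccc5)cc(OC)c4OCc4ccccc4)c3)[C@H]2CO)cc1OCc1ccccc1 | intermediate
35 | CNP0252244.1 | COc1ccc(C[C@@]2(O)CO[C@H](c3cc(OC)c(O)c(-c4cc([C@H]5c6cc(O)c(OC)cc6C[C@@](O)(CO)[C@@H]5CO)cc(OC)c4O)c3)[C@H]2CO)cc1O | target

**Step count.** Total: 24 steps. Longest linear sequence: 18 steps (6 → 7 → 9 → 10 → 11 → 12 → 19 → 20 → 21 → 23 → 24 → 25 → 28 → 29 → 31 → 32 → 33 → 34 → 35).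

**Steps most likely to fail**

Step 12. The electron-rich enol-ether alkene of 12 may react too slowly at C4, so that addition to the lactone carbonyl or proton abstraction at C5 takes over. The fallback uses known chemistry and the unsubstituted butenolide. Anion 17 (from 5) is added to 9 to give the lithium enolate F1, which is oxidised in the same flask with (camphorsulfonyl)oxaziridine to the hydroxy lactone F2. Benzyl trichloroacetimidate with catalytic TfOH converts it into the benzyl ether F3. LiN(i-Pr)2 then regenerates enolate 18 from F3, and alkylation with 14 returns to the route at 19.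

Step 24. Slow cleavage of the two tertiary benzyl ethers may leave time for reductive opening of the benzylic C2–O bond of the tetrahydrofuran. The fallback sets out from ketone 32, where no benzylic C–O bond other than the benzyl ethers exists. Hydrogenolysis there (H2, Pd(OH)2/C) gives the octahydroxy keto lactone F4. LiAlH4 reduces it to the free polyol F5. Brief treatment with dilute AcOH in aqueous THF closes the tetrahydrofuran through the para-quinone methide of ring B and arrives at 35.

Step 18. The congested enolate 27 may be oxidised incompletely, or it may be captured by the sulfonyl imine that the oxidant leaves behind. The fallback applies once step 12 has been reduced to practice. Anion 26 (from 25) is added to butenolide 12 instead of 9, which gives enolate 30 directly, and alkylation with 16 returns to the route at 31. Steps 18–20 collapse into one operation and no further compound F0 arises.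

**Further compounds**

F1 | step 12 | lithium enolate from 17 and 9, ring C dithianyl group at C4 trans to menthyloxy | [Li]OC1=C[C@@H](C2(SCCCS2)c2cc(OC)c(OCc3ccccc3)c(-c3cc(C4OCCO4)cc(OC)c3OCc3ccccc3)c2)[C@H](O[C@@H]2C[C@H](C)CC[C@H]2C(C)C)O1
F2 | step 12 | 3-hydroxy lactone of the ring C series, OH trans to dithianyl | O=C1O[C@@H](O[C@@H]2C[C@H](C)CC[C@H]2C(C)C)[C@H](C2(SCCCS2)c2cc(OC)c(OCc3ccccc3)c(-c3cc(C4OCCO4)cc(OC)c3OCc3ccccc3)c2)[C@H]1O
F3 | step 12 | O-benzyl ether of F2 | O=C1O[C@@H](O[C@@H]2C[C@H](C)CC[C@H]2C(C)C)[C@H](C2(SCCCS2)c2cc(OC)c(OCc3ccccc3)c(-c3cc(C4OCCO4)cc(OC)c3OCc3ccccc3)c2)[C@H]1OCc1ccccc1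
F4 | step 24 | octahydroxy keto lactone (32 without its eight benzyl groups) | O=C1O[C@@H](O[C@@H]2C[C@H](C)CC[C@H]2C(C)C)[C@H](C(=O)c2cc(OC)c(O)c(-c3cc([C@H]4c5cc(O)c(OC)cc5C[C@@](O)(CO)[C@@H]4CO)cc(OC)c3O)c2)[C@@]1(O)Cc2ccc(OC)c(O)c2
F5 | step 24 | free polyol (33 without its benzyl groups, carbinol as both epimers) | OC[C@H](C(O)c1cc(OC)c(O)c(-c2cc([C@H]3c4cc(O)c(OC)cc4C[C@@](O)(CO)[C@@H]3CO)cc(OC)c2O)c1)[C@@](CO)(O)Cc1ccc(OC)c(O)c1
F0 | step 18 | none | none
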